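**Retrosynthetic overview** (locants C1, O2, C3, C4, C4a, C5, C6, C7, C7a are those of the cyclopenta[c]pyran unit; C2' is the benzofuranone carbon that carries the acetoxy group)

1. Target 25 ⇐ 24 by α-acetoxylation at C2'; 24 ⇐ the C1 oxocarbenium ion from methyl acetal 19 plus silyl enol ether 23 (C1–C2' bond); the benzofuranone ring comes from phenol O-alkylation (20 → 22).
2. 19 ⇐ 16 by C3 lithiation/acylation; the dihydropyran ring (O2–C1, C3=C4) is closed from acetal–aldehyde 15, an iridodial-type 1,5-dicarbonyl on a finished cyclopentane.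
3. Cyclopentane ⇐ acyclic formyl diene 6 by rhodium-catalysed intramolecular hydroacylation that forms C5–C6 and sets C7; the C5 carbonyl it leaves is then deleted via the tosylhydrazone. Enabling feature: C5 and C6 are neighbouring unsubstituted ring CH2 groups and C6 lies next to methyl-bearing C7, so C5 can be a formyl carbon on C4a and C6=C7 the terminal alkene of an isopropenyl group on C7a (a pent-4-enal), at the junction of two isoprene-like C5 halves.
4. 6 ⇐ 3-methylbut-2-enal + nitrodiene 4 (from methacrolein and nitromethane) by one organocatalytic Michael addition that sets C4a and C7a; C7, C1 and C2' are relayed from these two centres.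
5. Ring order: cyclopentane (step 3), dihydropyran (step 9); benzofuranone made separately (step 12) and joined in step 14.

Key step: step 3

Assumption: (R)-BINAP is taken as the ligand antipode matched with 6 for the 3,4-trans ketone in step 3; both antipodes would be run first and (S)-BINAP used if the sense is opposite.

**Step 1**
Reactants: 1 methacrolein (2-methylprop-2-enal); 2 nitromethane
Product: 4 (E)-3-methyl-1-nitrobuta-1,3-diene, via nitro alcohol 3 (not isolated)
Conditions: MeNO2 (5 equiv), KOtBu (5 mol%), THF/tBuOH, −20 °C; then TFAA, Et3N, CH2Cl2, −20→0 °C; used at once as a solution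
Reagents that add atoms: none
Why: Henry (nitroaldol) reaction: the nitronate adds to the formyl carbon under cold, catalytic-base, short-contact conditions where 1,2-addition is faster than conjugate addition, and trifluoroacetylation with E1cB elimination then gives the conjugated (E)-nitroalkene.

**Step 2**
Reactants: 4 (E)-3-methyl-1-nitrobuta-1,3-diene; 5 3-methylbut-2-enal
Product: 6 (2S,3S)-4-nitro-2,3-di(prop-1-en-2-yl)butanal
Conditions: (S)-2-[diphenyl(trimethylsilyloxy)methyl]pyrrolidine (20 mol%), PhCO2H (20 mol%), 5 (2 equiv), toluene, 0 °C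
Reagents that add atoms: none
Why: Dienamine-mediated asymmetric Michael addition: the amine converts enal 5 into its cross-conjugated dienamine, whose α-carbon adds to the nitro-bearing alkene of 4 at the β-carbon (1,4 and not 1,6, because only this mode allows the compact synclinal iminium–nitronate transition state) on the face away from the diaryl(silyloxy)methyl group, which should set the two new centres as the syn (2S,3S) pair and leave the α-substituent as a deconjugated isopropenyl group.

**Step 3**
Reactants: 6 (2S,3S)-4-nitro-2,3-di(prop-1-en-2-yl)butanal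
Product: 7 (2S,3R,4S)-4-methyl-3-(nitromethyl)-2-(prop-1-en-2-yl)cyclopentan-1-one
Conditions: [Rh(nbd)((R)-BINAP)]BF4 (5 mol%, nbd removed with H2, then Ar), CH2Cl2, 25 °C
Reagents that add atoms: none
Why: Oxidative addition of the formyl C–H bond of 6 to the cationic monovalent rhodium centre gives an acyl rhodium hydride, the isopropenyl group on C3 inserts into Rh–H with hydride going to its substituted carbon and rhodium to the terminal CH2, and C–C reductive elimination from the six-membered acyl–alkyl rhodacycle forms the bond between the former formyl carbon and that CH2 (C5–C6 of the target). The closest known reaction type is the Rh–BINAP-catalysed intramolecular hydroacylation of 4-substituted and 3,4-disubstituted pent-4-enals to cyclopentanones. The cyclopentanone ring closes in a formally 5-endo-trig hydroacylation that runs through the rhodacycle, so no strained endo transition state is involved. The new stereocentre (C4 of 7, C7 of the target) arises when hydride is delivered to one face of the 1,1-disubstituted alkene; it is under catalyst control by the BINAP ligand, used in the sense matched with the existing C3 centre so that the methyl group ends up trans to the nitromethyl group. The step needs chemoselectivity between the two isopropenyl groups, which is built in because only the one on C3 completes a pent-4-enal (the one on C2 could only give a cyclobutanone), and it needs the C2 centre and its β,γ-alkene to survive, which the neutral, base-free medium at 25 °C should secure. Branching next to the formyl group slows decarbonylation, the usual competing path.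

**Step 4**
Reactants: 7 (2S,3R,4S)-4-methyl-3-(nitromethyl)-2-(prop-1-en-2-yl)cyclopentan-1-one
Product: 8 N'-[(2S,3R,4S)-4-methyl-3-(nitromethyl)-2-(prop-1-en-2-yl)cyclopentylidene]-4-methylbenzenesulfonohydrazide
Conditions: TsNHNH2 (1.1 equiv), MeOH, 25 °C
Reagents that add atoms: 4-methylbenzenesulfonohydrazide, Cc1ccc(cc1)S(=O)(=O)NN
Why: Condensation of the ketone with the sulfonyl hydrazide (hydrazone formation) under neutral conditions, chosen so that the enolisable C2 centre next to the carbonyl is not disturbed.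

**Step 5**
Reactants: 8 tosylhydrazone of 7
Product: 10 (1S,2R,3S)-1-methyl-2-(nitromethyl)-3-(prop-1-en-2-yl)cyclopentane, via hydrazinoborane 9 (not isolated)
Conditions: catecholborane, CHCl3, 0 °C; then NaOAc·3H2O, 60 °C
Reagents that add atoms: none
Why: Tosylhydrazone deoxygenation: hydride from the borane adds to C=N, acetate then induces loss of sulfinate to an alkyl diazene that extrudes N2 with hydrogen transfer to carbon, which removes the activating carbonyl of step 3 without base strong enough to touch the nitro group or the ring stereocentres.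

**Step 6**
Reactants: 10 (1S,2R,3S)-1-methyl-2-(nitromethyl)-3-(prop-1-en-2-yl)cyclopentane
Product: 12 (1S,2R,3S)-2-(dimethoxymethyl)-1-methyl-3-(prop-1-en-2-yl)cyclopentane, via sodium nitronate 11 (not isolated)
Conditions: NaOMe, MeOH, 0 °C; then added to H2SO4/MeOH, −40 °C
Reagents that add atoms: methanol, CO
Why: Nef reaction in its acetal-forming variant: the nitronate is quenched into cold methanolic H2SO4, where C-protonation and solvolysis give the dimethyl acetal directly, so that C1 reaches the aldehyde oxidation level without a free, epimerisable aldehyde next to the ring carbon and, at −40 °C, without protonation of the isopropenyl group.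

**Step 7**
Reactants: 12 (1S,2R,3S)-2-(dimethoxymethyl)-1-methyl-3-(prop-1-en-2-yl)cyclopentane
Product: 14 2-[(1R,2R,3S)-2-(dimethoxymethyl)-3-methylcyclopentyl]propan-1-ol (epimers at the side-chain CH), via alkylborane 13 (not isolated)
Conditions: 9-BBN, THF, 25 °C; then NaOH, H2O2, 0 °C
Reagents that add atoms: hydrogen peroxide, OO
Why: Anti-Markovnikov hydroboration of the 1,1-disubstituted alkene followed by oxidative work-up gives the primary alcohol; the new side-chain centre is formed as a mixture that converges when this carbon becomes sp2 in step 9.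

**Step 8**
Reactants: 14 2-[(1R,2R,3S)-2-(dimethoxymethyl)-3-methylcyclopentyl]propan-1-ol
Product: 15 2-[(1R,2R,3S)-2-(dimethoxymethyl)-3-methylcyclopentyl]propanal (epimers at the side-chain CH)
Conditions: DMP (triacetoxy periodinane), pyridine, CH2Cl2, 0→25 °C
Reagents that add atoms: none
Why: Periodinane oxidation of the primary alcohol to the aldehyde, buffered with pyridine to keep the dimethyl acetal intact.

**Step 9**
Reactants: 15 2-[(1R,2R,3S)-2-(dimethoxymethyl)-3-methylcyclopentyl]propanal
Product: 16 (1R,4aS,7S,7aR)-1-methoxy-4,7-dimethyl-1,4a,5,6,7,7a-hexahydrocyclopenta[c]pyran (major anomer; the 1S anomer is carried along)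
Conditions: PPTS (10 mol%), benzene, 80 °C, 4 Å MS
Reagents that add atoms: none
Why: Acid-catalysed cyclisation of a 5-oxo acetal to a 2-alkoxy-3,4-dihydro-2H-pyran: the oxocarbenium ion from the acetal is captured by the aldehyde oxygen (six-membered ring) and the resulting cation loses the adjacent side-chain proton, which forms O2–C1 and C3=C4 with the cis ring fusion already fixed by the two ring carbons, the anomeric centre settling in the axial (1R) form.

**Step 10**
Reactants: 16 (1R,4aS,7S,7aR)-1-methoxy-4,7-dimethyl-1,4a,5,6,7,7a-hexahydrocyclopenta[c]pyran; 17 N-methoxy-N,3-dimethylbutanamide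
Product: 19 1-[(1R,4aS,7S,7aR)-1-methoxy-4,7-dimethyl-1,4a,5,6,7,7a-hexahydrocyclopenta[c]pyran-3-yl]-3-methylbutan-1-one, via vinyllithium 18 (not isolated)
Conditions: tBuLi, THF, −78→0 °C; then 17, −78 °C; aq NH4Cl
Reagents that add atoms: none
Why: α-Lithiation of a cyclic enol ether at its vinylic C–H next to oxygen followed by acylation with an N-methoxy-N-methylamide, whose chelated tetrahedral adduct stops at the ketone stage.

**Step 11**
Reactants: 20 1-(2-hydroxy-6-methylphenyl)ethan-1-one
Product: 21 2-bromo-1-(2-hydroxy-6-methylphenyl)ethan-1-one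
Conditions: CuBr2 (2 equiv), EtOAc/CHCl3, reflux
Reagents that add atoms: copper dibromide, Br[Cu]Br
Why: α-Bromination of the aryl methyl ketone by CuBr2 through its copper-bound enol, selective for the side chain over the ring.

**Step 12**
Reactants: 21 2-bromo-1-(2-hydroxy-6-methylphenyl)ethan-1-one
Product: 22 4-methyl-1-benzofuran-3(2H)-one
Conditions: NaOAc, EtOH, reflux
Reagents that add atoms: none
Why: Intramolecular Williamson etherification (5-exo-tet) of the phenol onto the α-bromo ketone closes the furanone ring.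

**Step 13**
Reactants: 22 4-methyl-1-benzofuran-3(2H)-one
Product: 23 trimethyl[(4-methyl-1-benzofuran-3-yl)oxy]silane
Conditions: TMSOTf, Et3N, CH2Cl2, 0 °C; pentane, filtration
Reagents that add atoms: trimethylsilyl trifluoromethanesulfonate, C[Si](C)(C)OS(=O)(=O)C(F)(F)F
Why: Soft enolisation and O-silylation gives the aromatic 3-silyloxybenzofuran, a silyl enol ether that is nucleophilic at C2.

**Step 14**
Reactants: 19 1-[(1R,4aS,7S,7aR)-1-methoxy-4,7-dimethyl-1,4a,5,6,7,7a-hexahydrocyclopenta[c]pyran-3-yl]-3-methylbutan-1-one; 23 trimethyl[(4-methyl-1-benzofuran-3-yl)oxy]silane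
Product: 24 2-[(1R,4aS,7S,7aR)-4,7-dimethyl-3-(3-methylbutanoyl)-1,4a,5,6,7,7a-hexahydrocyclopenta[c]pyran-1-yl]-4-methyl-1-benzofuran-3(2H)-one (epimers at the benzofuranone C2)
Conditions: 23 (1.5 equiv), TMSOTf (0.2 equiv), CH2Cl2, −78→−40 °C
Reagents that add atoms: none
Why: Mukaiyama-type addition of the silyl enol ether to the cyclic oxocarbenium ion released from the anomeric methoxy group; attack on C1 from the convex face of the cis-fused bicycle, anti to the C7a–C7 bond, should set C1 as R, and the configuration of the benzofuranone α-carbon is left open because step 15 passes through its enol.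

**Step 15**
Reactants: 24 2-[(1R,4aS,7S,7aR)-4,7-dimethyl-3-(3-methylbutanoyl)-1,4a,5,6,7,7a-hexahydrocyclopenta[c]pyran-1-yl]-4-methyl-1-benzofuran-3(2H)-one
Product: 25 (2S)-2-[(1R,4aS,7S,7aR)-4,7-dimethyl-3-(3-methylbutanoyl)-1,4a,5,6,7,7a-hexahydrocyclopenta[c]pyran-1-yl]-4-methyl-3-oxo-2,3-dihydro-1-benzofuran-2-yl acetate (target)
Conditions: Pb(OAc)4, AcOH/benzene, 25 °C
Reagents that add atoms: lead tetraacetate, CC(=O)O[Pb](OC(C)=O)(OC(C)=O)OC(C)=O
Why: α-Acetoxylation of the enolisable benzofuranone by tetravalent lead through an enol lead triacetate with internal acetoxy transfer; with the C1–H bond eclipsing the enol double bond to avoid A(1,3) strain, the acetoxy group should enter from the face of the pyran oxygen, anti to the carbocyclic C7a side, which corresponds to the (S) quaternary centre.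

**Compound list**

1 | methacrolein (2-methylprop-2-enal) | CC(=C)C=O | starting material
2 | nitromethane | C[N+](=O)[O-] | starting material
3 | 3-methyl-1-nitrobut-3-en-2-ol (racemic, formed in situ) | CC(=C)C(O)C[N+](=O)[O-] | intermediate
4 | (E)-3-methyl-1-nitrobuta-1,3-diene | CC(=C)/C=C/[N+](=O)[O-] | intermediate
5 | 3-methylbut-2-enal | CC(C)=CC=O | starting material
6 | (2S,3S)-4-nitro-2,3-di(prop-1-en-2-yl)butanal | CC(=C)[C@@H](C=O)[C@@H](C(C)=C)C[N+](=O)[O-] | intermediate
7 | (2S,3R,4S)-4-methyl-3-(nitromethyl)-2-(prop-1-en-2-yl)cyclopentan-1-one | CC(=C)[C@H]1C(=O)C[C@H](C)[C@H]1C[N+](=O)[O-] | intermediate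
8 | N'-[(2S,3R,4S)-4-methyl-3-(nitromethyl)-2-(prop-1-en-2-yl)cyclopentylidene]-4-methylbenzenesulfonohydrazide (C=N geometry not assigned) | CC(=C)[C@H]1C(=NNS(=O)(=O)c2ccc(C)cc2)C[C@H](C)[C@H]1C[N+](=O)[O-] | intermediate
9 | N'-(1,3,2-benzodioxaborol-2-yl)-N'-[(2S,3R,4S)-4-methyl-3-(nitromethyl)-2-(prop-1-en-2-yl)cyclopentyl]-4-methylbenzenesulfonohydrazide (C1 epimers, formed in situ) | CC(=C)[C@H]1C(N(NS(=O)(=O)c2ccc(C)cc2)B2Oc3ccccc3O2)C[C@H](C)[C@H]1C[N+](=O)[O-] | intermediate
10 | (1S,2R,3S)-1-methyl-2-(nitromethyl)-3-(prop-1-en-2-yl)cyclopentane | CC(=C)[C@H]1CC[C@H](C)[C@H]1C[N+](=O)[O-] | intermediate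
11 | sodium nitronate (aci-nitro salt) of 10 (formed in situ) | CC(=C)[C@H]1CC[C@H](C)[C@H]1C=[N+]([O-])[O-].[Na+] | intermediate
12 | (1S,2R,3S)-2-(dimethoxymethyl)-1-methyl-3-(prop-1-en-2-yl)cyclopentane | CC(=C)[C@H]1CC[C@H](C)[C@H]1C(OC)OC | intermediate
13 | 9-{2-[(1R,2R,3S)-2-(dimethoxymethyl)-3-methylcyclopentyl]propyl}-9-borabicyclo[3.3.1]nonane (side-chain epimers, formed in situ) | CC(CB1C2CCCC1CCC2)[C@H]1CC[C@H](C)[C@H]1C(OC)OC | intermediate
14 | 2-[(1R,2R,3S)-2-(dimethoxymethyl)-3-methylcyclopentyl]propan-1-ol (side-chain epimers) | CC(CO)[C@H]1CC[C@H](C)[C@H]1C(OC)OC | intermediate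
15 | 2-[(1R,2R,3S)-2-(dimethoxymethyl)-3-methylcyclopentyl]propanal (side-chain epimers) | CC(C=O)[C@H]1CC[C@H](C)[C@H]1C(OC)OC | intermediate
16 | (1R,4aS,7S,7aR)-1-methoxy-4,7-dimethyl-1,4a,5,6,7,7a-hexahydrocyclopenta[c]pyran (major anomer shown) | CO[C@@H]1OC=C(C)[C@H]2CC[C@H](C)[C@@H]12 | intermediate
17 | N-methoxy-N,3-dimethylbutanamide | CC(C)CC(=O)N(C)OC | starting material
18 | [(1R,4aS,7S,7aR)-1-methoxy-4,7-dimethyl-1,4a,5,6,7,7a-hexahydrocyclopenta[c]pyran-3-yl]lithium (formed in situ) | CO[C@@H]1OC([Li])=C(C)[C@H]2CC[C@H](C)[C@@H]12 | intermediate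
19 | 1-[(1R,4aS,7S,7aR)-1-methoxy-4,7-dimethyl-1,4a,5,6,7,7a-hexahydrocyclopenta[c]pyran-3-yl]-3-methylbutan-1-one | CO[C@@H]1OC(C(=O)CC(C)C)=C(C)[C@H]2CC[C@H](C)[C@@H]12 | intermediate
20 | 1-(2-hydroxy-6-methylphenyl)ethan-1-one | CC(=O)c1c(C)cccc1O | starting material
21 | 2-bromo-1-(2-hydroxy-6-methylphenyl)ethan-1-one | O=C(CBr)c1c(C)cccc1O | intermediate
22 | 4-methyl-1-benzofuran-3(2H)-one | Cc1cccc2OCC(=O)c12 | intermediate
23 | trimethyl[(4-methyl-1-benzofuran-3-yl)oxy]silane | Cc1cccc2occ(O[Si](C)(C)C)c12 | intermediate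
24 | 2-[(1R,4aS,7S,7aR)-4,7-dimethyl-3-(3-methylbutanoyl)-1,4a,5,6,7,7a-hexahydrocyclopenta[c]pyran-1-yl]-4-methyl-1-benzofuran-3(2H)-one (epimers at the benzofuranone C2) | Cc1cccc2OC([C@@H]3OC(C(=O)CC(C)C)=C(C)[C@H]4CC[C@H](C)[C@H]43)C(=O)c12 | intermediate
25 | (2S)-2-[(1R,4aS,7S,7aR)-4,7-dimethyl-3-(3-methylbutanoyl)-1,4a,5,6,7,7a-hexahydrocyclopenta[c]pyran-1-yl]-4-methyl-3-oxo-2,3-dihydro-1-benzofuran-2-yl acetate | CC(=O)O[C@]1([C@@H]2OC(C(=O)CC(C)C)=C(C)[C@H]3CC[C@H](C)[C@H]32)Oc2cccc(C)c2C1=O | target

**Totals and risks**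

Total step count: 15. Longest linear sequence: 12 steps (steps 1–10, 14, 15).

Steps most likely to fail:

1. Step 3 (key step). The rhodium hydride may move the α-isopropenyl double bond into conjugation or epimerise the adjacent centre, the acyl rhodium species may decarbonylate, and the hydride delivery that sets the methyl-bearing centre may show poor facial selectivity. The fallback sets out from 2 and 5 and comes back at 7. It closes the same bond at the alkyne oxidation level and sets the methyl-bearing centre by substrate control. Nitromethane 2 would be added to commercial 3-(trimethylsilyl)prop-2-ynal (KOtBu cat.) to give 1-nitro-4-(trimethylsilyl)but-3-yn-2-ol F1, and dehydration (TFAA, Et3N) would give trimethyl[(3E)-4-nitrobut-3-en-1-yn-1-yl]silane F2. The dienamine Michael addition of 5 under the conditions of step 2 should give (2S,3S)-3-(nitromethyl)-2-(prop-1-en-2-yl)-5-(trimethylsilyl)pent-4-ynal F3. [Rh(dppe)]2(BF4)2 in acetone would then effect the intramolecular trans-hydroacylation of the alkyne (acyl carbon to the silyl-bearing alkyne carbon) to (4S,5S)-4-(nitromethyl)-5-(prop-1-en-2-yl)-2-(trimethylsilyl)cyclopent-2-en-1-one F4. Conjugate addition of Me2CuLi (excess, TMSCl, THF, −78 °C), anti to the neighbouring nitromethyl group, should give (3R,4S,5S)-3-methyl-4-(nitromethyl)-5-(prop-1-en-2-yl)-2-(trimethylsilyl)cyclopentan-1-one F5, and KF in MeOH would remove the silyl group to give 7.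

2. Step 10. Metalation may be incomplete or go to an allylic instead of the vinylic position, and the lithiated acetal may open. The fallback sets out from 15 and comes back at 19. It builds the acyl group before the pyran ring is closed. Wittig reaction of 15 with the ylide from (3-methylbutyl)triphenylphosphonium bromide (NaHMDS, THF, −78 °C) would give (1S,2R,3R)-2-(dimethoxymethyl)-1-methyl-3-[(3Z)-6-methylhept-3-en-2-yl]cyclopentane F6. Dihydroxylation (OsO4 cat., NMO) would give 2-[(1R,2R,3S)-2-(dimethoxymethyl)-3-methylcyclopentyl]-6-methylheptane-3,4-diol F7, and double Swern oxidation 2-[(1S,2R,3S)-2-(dimethoxymethyl)-3-methylcyclopentyl]-6-methylheptane-3,4-dione F8. The acid-catalysed acetal/carbonyl cyclisation of step 9 (PPTS, benzene, 4 Å MS), now through the inner keto group and its enolisable α-carbon, should give 19.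

3. Step 15. Oxygen may be delivered to the planar enol with poor facial selectivity, and the oxidant may attack other enolisable or electron-rich sites. The fallback sets out from 24 and comes back at 25. It replaces substrate control by reagent control and separates C–O bond formation from acylation. KHMDS (1.05 equiv, THF, −78 °C) would deprotonate only the benzofuranone to potassium 2-[(1R,4aS,7S,7aR)-4,7-dimethyl-3-(3-methylbutanoyl)-1,4a,5,6,7,7a-hexahydrocyclopenta[c]pyran-1-yl]-4-methyl-1-benzofuran-3-olate F9. The matched antipode of (camphorsulfonyl)oxaziridine would hydroxylate it to (2R)-2-[(1R,4aS,7S,7aR)-4,7-dimethyl-3-(3-methylbutanoyl)-1,4a,5,6,7,7a-hexahydrocyclopenta[c]pyran-1-yl]-2-hydroxy-4-methyl-1-benzofuran-3(2H)-one F10, and Ac2O, DMAP, Et3N would give 25.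

**Further compounds**

F1 | step 3 | 1-nitro-4-(trimethylsilyl)but-3-yn-2-ol (racemic, formed in situ) | C[Si](C)(C)C#CC(O)C[N+](=O)[O-]
F2 | step 3 | trimethyl[(3E)-4-nitrobut-3-en-1-yn-1-yl]silane | C[Si](C)(C)C#C/C=C/[N+](=O)[O-]
F3 | step 3 | (2S,3S)-3-(nitromethyl)-2-(prop-1-en-2-yl)-5-(trimethylsilyl)pent-4-ynal | CC(=C)[C@@H](C=O)[C@@H](C#C[Si](C)(C)C)C[N+](=O)[O-]
F4 | step 3 | (4S,5S)-4-(nitromethyl)-5-(prop-1-en-2-yl)-2-(trimethylsilyl)cyclopent-2-en-1-one | CC(=C)[C@H]1C(=O)C([Si](C)(C)C)=C[C@H]1C[N+](=O)[O-]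
F5 | step 3 | (3R,4S,5S)-3-methyl-4-(nitromethyl)-5-(prop-1-en-2-yl)-2-(trimethylsilyl)cyclopentan-1-one (C2 epimers) | CC(=C)[C@H]1C(=O)C([Si](C)(C)C)[C@H](C)[C@H]1C[N+](=O)[O-]
F6 | step 10 | (1S,2R,3R)-2-(dimethoxymethyl)-1-methyl-3-[(3Z)-6-methylhept-3-en-2-yl]cyclopentane (side-chain C2 epimers) | CC(/C=C\CC(C)C)[C@H]1CC[C@H](C)[C@H]1C(OC)OC
F7 | step 10 | 2-[(1R,2R,3S)-2-(dimethoxymethyl)-3-methylcyclopentyl]-6-methylheptane-3,4-diol (side-chain stereoisomers) | CC(C(O)C(O)CC(C)C)[C@H]1CC[C@H](C)[C@H]1C(OC)OC
F8 | step 10 | 2-[(1S,2R,3S)-2-(dimethoxymethyl)-3-methylcyclopentyl]-6-methylheptane-3,4-dione (side-chain C2 epimers) | CC(C(=O)C(=O)CC(C)C)[C@H]1CC[C@H](C)[C@H]1C(OC)OC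
F9 | step 15 | potassium 2-[(1R,4aS,7S,7aR)-4,7-dimethyl-3-(3-methylbutanoyl)-1,4a,5,6,7,7a-hexahydrocyclopenta[c]pyran-1-yl]-4-methyl-1-benzofuran-3-olate (formed in situ) | Cc1cccc2oc([C@@H]3OC(C(=O)CC(C)C)=C(C)[C@H]4CC[C@H](C)[C@H]43)c([O-])c12.[K+]
F10 | step 15 | (2R)-2-[(1R,4aS,7S,7aR)-4,7-dimethyl-3-(3-methylbutanoyl)-1,4a,5,6,7,7a-hexahydrocyclopenta[c]pyran-1-yl]-2-hydroxy-4-methyl-1-benzofuran-3(2H)-one | O[C@]1([C@@H]2OC(C(=O)CC(C)C)=C(C)[C@H]3CC[C@H](C)[C@H]32)Oc2cccc(C)c2C1=O
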